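The route rests on cutting the C4–C1' bond between ring A (C1 OMe, C3 OH, C5 CH2CH2Ar) and hydroquinone ring B. It exploits the fact that O-2' of ring B and the benzylic carbon Cα on C5 of ring A flank this tri-ortho-substituted axis: joined as an ester, they hold C4 and C1' within a six-membered ring. One palladium-catalysed intramolecular C–H arylation of an aryl 2-bromobenzoate therefore makes the biaryl bond and the lactone ring together, and the lactone carbonyl is kept as Cα. The precursor is a 4-(benzyloxy)phenyl 2-bromo-5-methoxybenzoate whose O-3 carries methoxymethyl, not benzyl, so that no second arene lies within reach of palladium.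

Key step: step 6

Remark on the protecting group: a benzyl ether on the oxygen next to the bromide would itself be a substrate for direct arylation (closure onto the benzyl ring to a 6H-benzo[c]chromene), so that oxygen carries a methoxymethyl group; benzyl is kept on rings B and C, where the palladium cannot reach it.

Assumption: the target SMILES carries no axial descriptor, so the biaryl axis (flanked by two hydroxyls and one CH2 group) is taken as freely rotating and no atroposelective control is planned.

Step 1
Reactants: 1 methyl 3-hydroxy-5-methoxybenzoate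
Product: 2 methyl 3-acetoxy-5-methoxybenzoate
Conditions: Ac2O, pyridine, DMAP (cat.), CH2Cl2, 0 °C → rt
Reagents that add atoms: acetic anhydride, CC(=O)OC(C)=O
Why: Base-promoted O-acylation of a phenol is routine, and the acetate turns the phenol oxygen into a weak donor so that the methoxy group alone directs the next step.

Step 2
Reactants: 2 methyl 3-acetoxy-5-methoxybenzoate
Product: 3 methyl 3-acetoxy-2-bromo-5-methoxybenzoate
Conditions: NBS (1.05 equiv), MeCN, rt → 50 °C
Reagents that add atoms: N-bromosuccinimide, O=C1CCC(=O)N1Br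
Why: Electrophilic aromatic bromination should go to C2, the carbon para to the methoxy group (the strongest donor) and ortho to the weakly donating acetoxy group, as in the para-bromination of 3-methoxyphenyl esters.

Step 3
Reactants: 3 methyl 3-acetoxy-2-bromo-5-methoxybenzoate
Product: 4 2-bromo-3-hydroxy-5-methoxybenzoic acid
Conditions: NaOH (4 equiv), MeOH/H2O, 50 °C; then aq. HCl to pH 2
Reagents that add atoms: sodium hydroxide, [Na+].[OH-]
Why: Saponification cleaves the aryl acetate and the methyl ester in one operation, and the aryl bromide is inert to aqueous hydroxide at this temperature.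

Step 4
Reactants: 4 2-bromo-3-hydroxy-5-methoxybenzoic acid
Product: 6 2-bromo-5-methoxy-3-(methoxymethoxy)benzoic acid, via methoxymethyl ester 5 (not isolated)
Conditions: MOMCl (3 equiv), i-Pr2NEt (4 equiv), CH2Cl2, 0 °C → rt; concentrate; LiOH, THF/MeOH/H2O, rt; then 1 M HCl to pH 4, 0 °C
Reagents that add atoms: chloromethyl methyl ether, COCCl; lithium hydroxide, [Li+].[OH-]
Why: Williamson-type O-alkylation of phenoxide and carboxylate gives the bis(methoxymethyl) compound, and hydroxide then hydrolyses only the acylal-type ester because an aryl methoxymethyl ether is stable to base.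

Step 5
Reactants: 6 2-bromo-5-methoxy-3-(methoxymethoxy)benzoic acid; 7 4-(benzyloxy)phenol
Product: 8 4-(benzyloxy)phenyl 2-bromo-5-methoxy-3-(methoxymethoxy)benzoate
Conditions: EDC·HCl (1.3 equiv), DMAP (0.2 equiv), CH2Cl2, rt
Reagents that add atoms: none
Why: Steglich esterification acylates the phenol under neutral carbodiimide/DMAP activation, avoiding the acid that would endanger the methoxymethyl ether.

Step 6
Reactants: 8 4-(benzyloxy)phenyl 2-bromo-5-methoxy-3-(methoxymethoxy)benzoate
Product: 9 2-(benzyloxy)-8-methoxy-10-(methoxymethoxy)-6H-benzo[c]chromen-6-one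
Conditions: Pd(OAc)2 (10 mol %), PCy3·HBF4 (20 mol %), K2CO3 (2.5 equiv), pivalic acid (30 mol %), DMA, 130 °C, argon
Reagents that add atoms: none
Why: Zerovalent palladium formed from Pd(OAc)2 and PCy3 should insert into the C–Br bond of 8, the divalent arylpalladium species then palladates the C–H ortho to the ester oxygen on the 4-(benzyloxy)phenyl ring by carboxylate/carbonate-assisted concerted metalation–deprotonation, and reductive elimination from the seven-membered palladacycle forms the C10a–C10b biaryl bond. The closest known reaction type is the intramolecular palladium-catalysed direct arylation of aryl 2-halobenzoates to 6H-benzo[c]chromen-6-ones, the biaryl lactone approach to hindered biaryls. The one new ring, the six-membered pyranone, closes by aryl–aryl bond formation between two sp2 carbons that the ester holds five atoms apart, so the crowded axis forms intramolecularly. No stereocenter is created, and the bridged axis is twisted but configurationally mobile. The step needs site selectivity on ring B and chemoselectivity for the ester-linked arene: the tether reaches only the two ortho carbons of the para-substituted phenol ester, which are equivalent, the bromide para to the methoxy group fixes the site on ring A, and the methoxymethyl ether next to the bromide offers no arene C–H for a competing six-membered closure, while the ring B benzyl ether lies out of reach.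

Step 7
Reactants: 9 2-(benzyloxy)-8-methoxy-10-(methoxymethoxy)-6H-benzo[c]chromen-6-one
Product: 10 2-(benzyloxy)-8-methoxy-10-(methoxymethoxy)-6H-benzo[c]chromen-6-ol (racemic at C6)
Conditions: i-Bu2AlH (1.2 equiv), CH2Cl2, −78 °C; MeOH, then aq. potassium sodium tartrate
Reagents that add atoms: none
Why: Partial hydride reduction of a lactone with i-Bu2AlH stops at the aluminium hemiacetal at −78 °C and gives the lactol on work-up; its new hemiacetal carbon forms as a racemate and is destroyed in step 9.

Step 8
Reactants: 11 3-(benzyloxy)benzyl bromide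
Product: 12 [3-(benzyloxy)benzyl]triphenylphosphonium bromide
Conditions: PPh3 (1.05 equiv), toluene, reflux
Reagents that add atoms: triphenylphosphine, c1ccc(cc1)P(c1ccccc1)c1ccccc1
Why: SN2 quaternisation of triphenylphosphine by a benzylic bromide is reliable, and the salt should crystallise from the hot toluene.

Step 9
Reactants: 10 2-(benzyloxy)-8-methoxy-10-(methoxymethoxy)-6H-benzo[c]chromen-6-ol; 12 [3-(benzyloxy)benzyl]triphenylphosphonium bromide
Product: 15 5-(benzyloxy)-2'-{2-[3-(benzyloxy)phenyl]ethenyl}-4'-methoxy-6'-(methoxymethoxy)-[1,1'-biphenyl]-2-ol (E/Z mixture), via phosphorus ylide 13 (not isolated), via ring-opened hydroxy aldehyde 14 (not isolated)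
Conditions: 12 (2.5 equiv), KOt-Bu (3.5 equiv), THF, 0 °C; then 10, 0 °C → 50 °C
Reagents that add atoms: none
Why: In this Wittig olefination the base opens the lactol to its phenoxide aldehyde, which the semistabilised benzylic ylide, used in excess, should convert into the stilbene; the alkene geometry is irrelevant because the double bond is saturated in step 10.

Step 10
Reactants: 15 5-(benzyloxy)-2'-{2-[3-(benzyloxy)phenyl]ethenyl}-4'-methoxy-6'-(methoxymethoxy)-[1,1'-biphenyl]-2-ol
Product: 17 2-{2-hydroxy-6-[2-(3-hydroxyphenyl)ethyl]-4-methoxyphenyl}benzene-1,4-diol (target), via methoxymethyl ether 16 (not isolated)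
Conditions: H2 (1 atm), Pd/C (10 %), EtOAc/MeOH, rt; filter; then HCl (2 M in MeOH), 40 °C, argon
Reagents that add atoms: none
Why: Catalytic hydrogenation saturates the stilbene and hydrogenolyses both benzyl ethers, and acid-catalysed acetal methanolysis then removes the methoxymethyl group; the alkene is reduced first so that the free phenol cannot add to it under acid.

Compound list
1 | methyl 3-hydroxy-5-methoxybenzoate | COC(=O)c1cc(O)cc(OC)c1 | starting material
2 | methyl 3-acetoxy-5-methoxybenzoate | COC(=O)c1cc(OC(C)=O)cc(OC)c1 | intermediate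
3 | methyl 3-acetoxy-2-bromo-5-methoxybenzoate | COC(=O)c1cc(OC)cc(OC(C)=O)c1Br | intermediate
4 | 2-bromo-3-hydroxy-5-methoxybenzoic acid | COc1cc(O)c(Br)c(C(=O)O)c1 | intermediate
5 | methoxymethyl 2-bromo-5-methoxy-3-(methoxymethoxy)benzoate | COCOC(=O)c1cc(OC)cc(OCOC)c1Br | intermediate
6 | 2-bromo-5-methoxy-3-(methoxymethoxy)benzoic acid | COCOc1cc(OC)cc(C(=O)O)c1Br | intermediate
7 | 4-(benzyloxy)phenol | Oc1ccc(OCc2ccccc2)cc1 | starting material
8 | 4-(benzyloxy)phenyl 2-bromo-5-methoxy-3-(methoxymethoxy)benzoate | O=C(Oc1ccc(OCc2ccccc2)cc1)c1cc(OC)cc(OCOC)c1Br | intermediate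
9 | 2-(benzyloxy)-8-methoxy-10-(methoxymethoxy)-6H-benzo[c]chromen-6-one | O=C1Oc2ccc(OCc3ccccc3)cc2-c2c(OCOC)cc(OC)cc21 | intermediate
10 | 2-(benzyloxy)-8-methoxy-10-(methoxymethoxy)-6H-benzo[c]chromen-6-ol (racemic at C6) | OC1Oc2ccc(OCc3ccccc3)cc2-c2c(OCOC)cc(OC)cc21 | intermediate
11 | 3-(benzyloxy)benzyl bromide | BrCc1cccc(OCc2ccccc2)c1 | starting material
12 | [3-(benzyloxy)benzyl]triphenylphosphonium bromide | [Br-].c1ccc(COc2cccc(C[P+](c3ccccc3)(c3ccccc3)c3ccccc3)c2)cc1 | intermediate
13 | [3-(benzyloxy)benzylidene]triphenylphosphorane | c1ccc(COc2cccc(C=P(c3ccccc3)(c3ccccc3)c3ccccc3)c2)cc1 | intermediate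
14 | 5'-(benzyloxy)-2'-hydroxy-4-methoxy-6-(methoxymethoxy)-[1,1'-biphenyl]-2-carbaldehyde | O=Cc1cc(OC)cc(OCOC)c1-c1cc(OCc2ccccc2)ccc1O | intermediate
15 | 5-(benzyloxy)-2'-{2-[3-(benzyloxy)phenyl]ethenyl}-4'-methoxy-6'-(methoxymethoxy)-[1,1'-biphenyl]-2-ol (E/Z mixture) | COCOc1cc(OC)cc(C=Cc2cccc(OCc3ccccc3)c2)c1-c1cc(OCc2ccccc2)ccc1O | intermediate
16 | 2-{2-[2-(3-hydroxyphenyl)ethyl]-4-methoxy-6-(methoxymethoxy)phenyl}benzene-1,4-diol | COCOc1cc(OC)cc(CCc2cccc(O)c2)c1-c1cc(O)ccc1O | intermediate
17 | 2-{2-hydroxy-6-[2-(3-hydroxyphenyl)ethyl]-4-methoxyphenyl}benzene-1,4-diol (no stereocenter) | COc1cc(O)c(-c2cc(O)ccc2O)c(CCc2cccc(O)c2)c1 | target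

Total step count: 10. Longest linear sequence: 9 steps (steps 1–7, 9 and 10); step 8 is a one-step side branch.

Steps most likely to fail

Step 6. Carbonate-induced cleavage of the aryl ester or protodebromination may outrun the C–H palladation, because the ester prefers a conformation that keeps ring B away from the palladium and the bromide is flanked on both sides. The fallback replaces the tethered C–H arylation by an intermolecular Suzuki–Miyaura coupling followed by lactonisation; it sets out from 6 and 7 and comes back at 9.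
- Acid 6 is methylated (MeI, K2CO3, DMF) to methyl 2-bromo-5-methoxy-3-(methoxymethoxy)benzoate F1.
- Phenol 7 is brominated ortho to the hydroxyl (NBS, CH2Cl2, 0 °C) to 4-(benzyloxy)-2-bromophenol F2.
- Miyaura borylation of F2 (B2pin2, Pd(dppf)Cl2, KOAc, dioxane, 90 °C) should give 4-(benzyloxy)-2-(4,4,5,5-tetramethyl-1,3,2-dioxaborolan-2-yl)phenol F3.
- Coupling of F1 with F3 (Pd(OAc)2, SPhos, K3PO4, toluene/H2O, 90 °C) should give methyl 5'-(benzyloxy)-2'-hydroxy-4-methoxy-6-(methoxymethoxy)-[1,1'-biphenyl]-2-carboxylate F4.
- The phenoxide of F4 should close onto the neighbouring ester in the basic medium, or on adjusting to pH 4, to give lactone 9.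

Step 2. Bromination may spread to the carbon para to the acetoxy group or to the carbon between the two oxygens, or run on to a dibromide, giving isomers that are hard to separate. The fallback changes the regiocontrol element from deactivation of the phenol to delivery of bromine by the free phenol; it sets out from 1 and comes back at 4.
- Amine-mediated ortho-bromination of 1 (NBS, i-Pr2NH (10 mol %), CH2Cl2, 0 °C) should give methyl 2-bromo-3-hydroxy-5-methoxybenzoate F5. The hydrogen-bonded phenol directs bromine to its ortho carbons, and of these only C2 is also para to the methoxy group.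
- Saponification of F5 (NaOH, MeOH/H2O, then HCl) gives 4.

Step 9. Olefination may stall because the lactolate opens only partly to an aldehyde that is crowded by the biaryl, and forcing may degrade the material. The fallback avoids the lactol; it sets out from 9 and comes back at 16 inside step 10.
- Full reduction of 9 (LiAlH4, THF, 0 °C) should give 5-(benzyloxy)-2'-(hydroxymethyl)-4'-methoxy-6'-(methoxymethoxy)-[1,1'-biphenyl]-2-ol F6.
- Chemoselective phenol alkylation of F6 (BnBr, K2CO3, acetone, reflux) gives [2',5'-bis(benzyloxy)-4-methoxy-6-(methoxymethoxy)-[1,1'-biphenyl]-2-yl]methanol F7.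
- Benzylic oxidation of F7 (MnO2, CH2Cl2, rt) gives 2',5'-bis(benzyloxy)-4-methoxy-6-(methoxymethoxy)-[1,1'-biphenyl]-2-carbaldehyde F8, a stable open aldehyde.
- Wittig reaction of F8 with ylide 13 (from 12 and KOt-Bu, THF) should give 2',5'-bis(benzyloxy)-2-{2-[3-(benzyloxy)phenyl]ethenyl}-4-methoxy-6-(methoxymethoxy)-1,1'-biphenyl F9.
- Hydrogenation of F9 (H2, Pd/C, EtOAc/MeOH) gives 16, which the acid stage of step 10 converts into 17.

Further compounds
F1 | step 6 | methyl 2-bromo-5-methoxy-3-(methoxymethoxy)benzoate | COC(=O)c1cc(OC)cc(OCOC)c1Br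
F2 | step 6 | 4-(benzyloxy)-2-bromophenol | Oc1ccc(OCc2ccccc2)cc1Br
F3 | step 6 | 4-(benzyloxy)-2-(4,4,5,5-tetramethyl-1,3,2-dioxaborolan-2-yl)phenol | CC1(C)OB(OC1(C)C)c1cc(OCc2ccccc2)ccc1O
F4 | step 6 | methyl 5'-(benzyloxy)-2'-hydroxy-4-methoxy-6-(methoxymethoxy)-[1,1'-biphenyl]-2-carboxylate | COC(=O)c1cc(OC)cc(OCOC)c1-c1cc(OCc2ccccc2)ccc1O
F5 | step 2 | methyl 2-bromo-3-hydroxy-5-methoxybenzoate | COC(=O)c1cc(OC)cc(O)c1Br
F6 | step 9 | 5-(benzyloxy)-2'-(hydroxymethyl)-4'-methoxy-6'-(methoxymethoxy)-[1,1'-biphenyl]-2-ol | OCc1cc(OC)cc(OCOC)c1-c1cc(OCc2ccccc2)ccc1O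
F7 | step 9 | [2',5'-bis(benzyloxy)-4-methoxy-6-(methoxymethoxy)-[1,1'-biphenyl]-2-yl]methanol | OCc1cc(OC)cc(OCOC)c1-c1cc(OCc2ccccc2)ccc1OCc1ccccc1
F8 | step 9 | 2',5'-bis(benzyloxy)-4-methoxy-6-(methoxymethoxy)-[1,1'-biphenyl]-2-carbaldehyde | O=Cc1cc(OC)cc(OCOC)c1-c1cc(OCc2ccccc2)ccc1OCc1ccccc1
F9 | step 9 | 2',5'-bis(benzyloxy)-2-{2-[3-(benzyloxy)phenyl]ethenyl}-4-methoxy-6-(methoxymethoxy)-1,1'-biphenyl (E/Z mixture) | COCOc1cc(OC)cc(C=Cc2cccc(OCc3ccccc3)c2)c1-c1cc(OCc2ccccc2)ccc1OCc1ccccc1
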